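**Retrosynthetic overview**

1. The amino group is introduced last, from a 2‑bromoquinone (azide addition–elimination, then reductive loss of N2); the quinone comes from a 1,4‑dimethoxynaphthalene and the acid from an aldehyde.
2. C5=C6 is cut to an aryl keto‑ylide and the meso all‑syn dialdehyde OHC–CH(Me)–CH(OTBS)–CH(Me)–CHO; one catalytic, enantiotopic‑group‑selective Wittig reaction joins the halves and fixes 2R,3S,4R.
3. The meso dialdehyde comes from double syn‑selective Rh‑catalysed hydroboration of silylated 2,4‑dimethylpenta‑1,4‑dien‑3‑ol (methacrolein + isopropenylmagnesium bromide), then Swern oxidation.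
4. The ylide comes from ortho‑acylation of a 2‑naphthol with propanoyl chloride (position peri to OMe), α‑bromination and PPh3.
5. Ring order: the benzenoid ring is made first, by Diels–Alder reaction of a 2‑silyloxy‑3‑methylbutadiene with 2,6‑dibromo‑1,4‑benzoquinone and aromatisation (quinone ring stored as its dimethyl ether, the surviving Br marking the C–N carbon); the quinone ring is unmasked after the coupling; the chain contains no ring.

Assumption: 2 (THF solution), 10 and 15 are purchased; which enantiomer of the step‑11 catalyst gives 21 (reaction at the formyl group on the (S)‑configured α‑carbon of 7) is fixed in a first screen, both enantiomers being available.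

**Route**

Step 1
Reactants: 1 methacrolein; 2 isopropenylmagnesium bromide
Product: 3 2,4-dimethylpenta-1,4-dien-3-ol
Conditions: THF, −78 → 0 °C; then H2O
Reagents that add atoms: none
Why: Grignard 1,2‑addition of the alkenylmagnesium reagent to the enal carbonyl; the carbinol carbon carries two identical isopropenyl groups, so no stereocentre is formed.

Step 2
Reactants: 3 2,4-dimethylpenta-1,4-dien-3-ol
Product: 4 tert-butyl[(2,4-dimethylpenta-1,4-dien-3-yl)oxy]dimethylsilane
Conditions: TBSCl, imidazole, DMF, 23 °C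
Reagents that add atoms: tert-butyldimethylsilyl chloride CC(C)(C)[Si](C)(C)Cl
Why: Standard silylation of a secondary alcohol; the bulky silyl ether gives the best syn selectivity in step 3 and lasts until step 14.

Step 3
Reactants: 4 silyl ether of the dienol
Product: 6 meso-(2R,4S)-3-[(tert-butyldimethylsilyl)oxy]-2,4-dimethylpentane-1,5-diol, via bis-catecholboronate 5 (not isolated)
Conditions: catecholborane (3 equiv), RhCl(PPh3)3 (4 mol %), THF, 23 °C; then NaOH, H2O2, 0 → 23 °C
Reagents that add atoms: catecholborane B1Oc2ccccc2O1 (boron and catecholate stay only in 5); hydrogen peroxide OO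
Why: Rh(I)‑catalysed hydroboration of 1,1‑disubstituted allylic silyl ethers, then oxidation, adds H–B anti‑Markovnikov and syn to the silyloxy carbon at each alkene, giving the 2,3‑syn‑3,4‑syn triad as an achiral meso diol (the chiral syn,anti isomer is removed by chromatography).

Step 4
Reactants: 6 meso diol
Product: 7 meso-(2R,4S)-3-[(tert-butyldimethylsilyl)oxy]-2,4-dimethylpentanedial
Conditions: (COCl)2, DMSO, CH2Cl2, −78 °C; then Et3N, −78 → −30 °C; used crude at once
Reagents that add atoms: none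
Why: Swern oxidation activates both hydroxyls before base is added, so the dialdehyde forms instead of a lactol or lactone and the α‑centres do not epimerise at low temperature; 7 is still meso.

Step 5
Reactants: 8 3-methylbut-3-en-2-one
Product: 9 [(3-methylbuta-1,3-dien-2-yl)oxy]tri(propan-2-yl)silane
Conditions: TIPSOTf, Et3N, CH2Cl2, 0 °C
Reagents that add atoms: triisopropylsilyl trifluoromethanesulfonate CC(C)[Si](OS(=O)(=O)C(F)(F)F)(C(C)C)C(C)C
Why: Soft enolisation and O‑silylation of the methyl ketone (only the CH3 side can enolise) gives the 2‑silyloxy diene.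

Step 6
Reactants: 9 silyloxy diene; 10 2,6-dibromo-1,4-benzoquinone
Product: 13 [(6-bromo-5,8-dimethoxy-3-methylnaphthalen-2-yl)oxy]tri(propan-2-yl)silane, via cycloadduct 11 (not isolated), via hydroquinone 12 (not isolated)
Conditions: toluene, 23 °C, Ar; then K2CO3, Me2SO4, acetone, 56 °C, Ar
Reagents that add atoms: dimethyl sulfate COS(=O)(=O)OC
Why: Halogen‑directed Diels–Alder reaction (the nucleophilic CH2 terminus next to C–OSi bonds to the bromine‑free quinone carbon), then base‑induced HBr loss and enolisation aromatise the adduct to the hydroquinone, which is O‑methylated in the same flask; the surviving Br sits on the carbon that will carry nitrogen and the stereocentres of racemic 11 are erased.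

Step 7
Reactants: 13 aryl silyl ether
Product: 14 6-bromo-5,8-dimethoxy-3-methylnaphthalen-2-ol
Conditions: TBAF, THF, 0 °C; then AcOH
Reagents that add atoms: none
Why: Fluoride cleavage of the aryl silyl ether frees the naphthol needed to direct the acylation.

Step 8
Reactants: 14 naphthol; 15 propanoyl chloride
Product: 16 1-(6-bromo-2-hydroxy-5,8-dimethoxy-3-methylnaphthalen-1-yl)propan-1-one
Conditions: TiCl4, CH2Cl2, 0 → 23 °C; then cold 1 M HCl
Reagents that add atoms: none
Why: Titanium‑naphthoxide‑directed ortho Friedel–Crafts acylation goes to the only free ortho position, which is also the intrinsically most nucleophilic α‑carbon of a 2‑naphthol.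

Step 9
Reactants: 16 hydroxy ketone
Product: 18 rac-2-bromo-1-{6-bromo-2-[(tert-butyldimethylsilyl)oxy]-5,8-dimethoxy-3-methylnaphthalen-1-yl}propan-1-one, via bis-silyl enol ether 17 (not isolated)
Conditions: TBSOTf (2.4 equiv), Et3N, CH2Cl2, 0 → 23 °C; then NBS, THF, −78 °C
Reagents that add atoms: tert-butyldimethylsilyl trifluoromethanesulfonate CC(C)(C)[Si](C)(C)OS(=O)(=O)C(F)(F)F; N-bromosuccinimide BrN1C(=O)CCC1=O
Why: One silylation protects the phenol and converts the ketone into its silyl enol ether, whose bromination with NBS is much faster than bromination of the arene; the CHBr centre is racemic and is removed in step 10.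

Step 10
Reactants: 18 α-bromo ketone
Product: 20 1-{6-bromo-2-[(tert-butyldimethylsilyl)oxy]-5,8-dimethoxy-3-methylnaphthalen-1-yl}-2-(triphenyl-λ5-phosphanylidene)propan-1-one, via phosphonium bromide 19 (not isolated)
Conditions: PPh3, toluene, 80 °C; then aq Na2CO3, CH2Cl2, 23 °C
Reagents that add atoms: triphenylphosphine c1ccc(cc1)P(c1ccccc1)c1ccccc1
Why: SN2 quaternisation of PPh3 by the α‑bromo ketone and deprotonation of the acidic α‑CH give the keto‑stabilised Wittig ylide.

Step 11
Reactants: 20 keto-ylide; 7 meso dialdehyde (1.5 equiv)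
Product: 21 (2R,3S,4R,5E)-7-{6-bromo-2-[(tert-butyldimethylsilyl)oxy]-5,8-dimethoxy-3-methylnaphthalen-1-yl}-3-[(tert-butyldimethylsilyl)oxy]-2,4,6-trimethyl-7-oxohept-5-enal
Conditions: chiral 2‑arylpyrrolidine amido‑thiourea hydrogen‑bond donor (15 mol %), 4 Å MS, toluene, 0 → 23 °C, 48–72 h
Reagents that add atoms: none
Why: Proposed new method: an enantiotopic‑group‑selective Wittig olefination catalysed by a non‑basic chiral hydrogen‑bond donor – the thiourea binds one formyl oxygen (LUMO lowering and oxyanion stabilisation in the oxaphosphetane‑forming transition state, with cation–π contact of its aryl group to phosphorus), and because the two formyl groups of meso 7 sit next to α‑stereocentres of opposite configuration their Felkin‑preferred faces are mirror images, so a catalyst that favours one carbonyl face olefinates only the formyl group on the (S)‑α‑carbon, while over‑reaction of the minor enantiomer to the meso bis‑enone raises the ee further; the uncatalysed reaction of this hindered α‑methyl keto‑ylide is negligible at 23 °C, the ylide gives the (E)‑trisubstituted enone, and this single step forms C5=C6 and fixes C2, C3 and C4 as 2R,3S,4R (first non‑racemic compound of the route); closest known reaction types: Brønsted‑acid‑ or hydrogen‑bond‑donor‑accelerated Wittig reactions of stabilised ylides, the hydrogen‑bond‑donor‑catalysed desymmetrising Wittig olefination of 4‑substituted cyclohexanones, and the auxiliary‑based (chiral phosphonate) Horner–Wadsworth–Emmons desymmetrisation of meso‑dialdehydes.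

Step 12
Reactants: 21 enone aldehyde
Product: 22 (2R,3S,4R,5E)-7-{6-bromo-2-[(tert-butyldimethylsilyl)oxy]-5,8-dimethoxy-3-methylnaphthalen-1-yl}-3-[(tert-butyldimethylsilyl)oxy]-2,4,6-trimethyl-7-oxohept-5-enoic acid
Conditions: NaClO2, NaH2PO4, 2-methylbut-2-ene (20 equiv), t-BuOH/H2O, 0 → 23 °C
Reagents that add atoms: sodium chlorite [Na+].[O-]Cl=O
Why: Pinnick oxidation converts the aldehyde to the acid without epimerising C2, and the alkene scavenger keeps HOCl away from the electron‑rich arene.

Step 13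
Reactants: 22 dimethoxynaphthalene acid
Product: 23 (2R,3S,4R,5E)-7-{6-bromo-2-[(tert-butyldimethylsilyl)oxy]-3-methyl-5,8-dioxo-5,8-dihydronaphthalen-1-yl}-3-[(tert-butyldimethylsilyl)oxy]-2,4,6-trimethyl-7-oxohept-5-enoic acid
Conditions: (NH4)2Ce(NO3)6 (2.5 equiv), MeCN/H2O, 0 °C
Reagents that add atoms: water O
Why: CAN oxidative demethylation turns the 1,4‑dimethoxy ring into the 1,4‑quinone, while the fully substituted acyl/silyloxy ring cannot form a para‑quinone.

Step 14
Reactants: 23 bis-silylated bromoquinone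
Product: 24 (2R,3S,4R,5E)-7-(6-bromo-2-hydroxy-3-methyl-5,8-dioxo-5,8-dihydronaphthalen-1-yl)-3-hydroxy-2,4,6-trimethyl-7-oxohept-5-enoic acid
Conditions: 48% aq HF, MeCN, 0 → 23 °C
Reagents that add atoms: none
Why: Acidic fluoride removes both silyl ethers (any aryl silyl ether already lost in step 13 converges here) without retro‑aldol, elimination or oxa‑Michael ring closure.

Step 15
Reactants: 24 bromoquinone
Product: 26 (2R,3S,4R,5E)-7-(6-amino-2-hydroxy-3-methyl-5,8-dioxo-5,8-dihydronaphthalen-1-yl)-3-hydroxy-2,4,6-trimethyl-7-oxohept-5-enoic acid, via azidoquinone 25 (not isolated)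
Conditions: NaN3, THF/H2O, 0 → 23 °C, dark; then aq Na2S2O4 (1.2 equiv); air; acidify to pH 3
Reagents that add atoms: sodium azide [Na+].[N-]=[N+]=[N-]
Why: Addition–elimination of azide at the bromine‑bearing carbon (also the β‑carbon of the more electrophilic quinone carbonyl), then dithionite reduction to the azidohydroquinone, which loses N2 by internal redox to the 2‑aminoquinone; no stereocentre is touched.

**Compound list**

1 | methacrolein (2-methylprop-2-enal) | C=C(C)C=O | starting material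
2 | isopropenylmagnesium bromide (prop-1-en-2-ylmagnesium bromide, THF solution) | C=C(C)[Mg]Br | starting material
3 | 2,4-dimethylpenta-1,4-dien-3-ol (achiral) | C=C(C)C(O)C(C)=C | intermediate
4 | tert-butyl[(2,4-dimethylpenta-1,4-dien-3-yl)oxy]dimethylsilane | C=C(C)C(O[Si](C)(C)C(C)(C)C)C(C)=C | intermediate
5 | 2,2'-{(2R,4S)-3-[(tert-butyldimethylsilyl)oxy]-2,4-dimethylpentane-1,5-diyl}bis(1,3,2-benzodioxaborole), meso, all-syn | O1c2ccccc2OB1C[C@@H](C)[C@H](O[Si](C)(C)C(C)(C)C)[C@@H](C)CB1Oc2ccccc2O1 | intermediate (not isolated)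
6 | meso-(2R,4S)-3-[(tert-butyldimethylsilyl)oxy]-2,4-dimethylpentane-1,5-diol (2,3-syn, 3,4-syn) | OC[C@@H](C)[C@H](O[Si](C)(C)C(C)(C)C)[C@@H](C)CO | intermediate
7 | meso-(2R,4S)-3-[(tert-butyldimethylsilyl)oxy]-2,4-dimethylpentanedial (2,3-syn, 3,4-syn) | O=C[C@@H](C)[C@H](O[Si](C)(C)C(C)(C)C)[C@@H](C)C=O | intermediate
8 | 3-methylbut-3-en-2-one | CC(=O)C(C)=C | starting material
9 | [(3-methylbuta-1,3-dien-2-yl)oxy]tri(propan-2-yl)silane | C=C(C)C(=C)O[Si](C(C)C)(C(C)C)C(C)C | intermediate
10 | 2,6-dibromocyclohexa-2,5-diene-1,4-dione (2,6-dibromo-1,4-benzoquinone) | O=C1C=C(Br)C(=O)C(Br)=C1 | starting material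
11 | rac-cis-2,8a-dibromo-7-methyl-6-{[tri(propan-2-yl)silyl]oxy}-4a,5,8,8a-tetrahydronaphthalene-1,4-dione (one enantiomer drawn) | O=C1C(Br)=CC(=O)[C@@H]2CC(O[Si](C(C)C)(C(C)C)C(C)C)=C(C)C[C@]12Br | intermediate (not isolated)
12 | 2-bromo-7-methyl-6-{[tri(propan-2-yl)silyl]oxy}naphthalene-1,4-diol | Cc1cc2c(O)c(Br)cc(O)c2cc1O[Si](C(C)C)(C(C)C)C(C)C | intermediate (not isolated)
13 | [(6-bromo-5,8-dimethoxy-3-methylnaphthalen-2-yl)oxy]tri(propan-2-yl)silane | Cc1cc2c(OC)c(Br)cc(OC)c2cc1O[Si](C(C)C)(C(C)C)C(C)C | intermediate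
14 | 6-bromo-5,8-dimethoxy-3-methylnaphthalen-2-ol | Cc1cc2c(OC)c(Br)cc(OC)c2cc1O | intermediate
15 | propanoyl chloride | CCC(Cl)=O | starting material
16 | 1-(6-bromo-2-hydroxy-5,8-dimethoxy-3-methylnaphthalen-1-yl)propan-1-one | CCC(=O)c1c(O)c(C)cc2c(OC)c(Br)cc(OC)c12 | intermediate
17 | tert-butyl{[(1Z)-1-{6-bromo-2-[(tert-butyldimethylsilyl)oxy]-5,8-dimethoxy-3-methylnaphthalen-1-yl}prop-1-en-1-yl]oxy}dimethylsilane | C/C=C(\O[Si](C)(C)C(C)(C)C)c1c(O[Si](C)(C)C(C)(C)C)c(C)cc2c(OC)c(Br)cc(OC)c12 | intermediate (not isolated)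
18 | rac-2-bromo-1-{6-bromo-2-[(tert-butyldimethylsilyl)oxy]-5,8-dimethoxy-3-methylnaphthalen-1-yl}propan-1-one | CC(Br)C(=O)c1c(O[Si](C)(C)C(C)(C)C)c(C)cc2c(OC)c(Br)cc(OC)c12 | intermediate
19 | rac-(1-{6-bromo-2-[(tert-butyldimethylsilyl)oxy]-5,8-dimethoxy-3-methylnaphthalen-1-yl}-1-oxopropan-2-yl)triphenylphosphonium bromide | CC([P+](c1ccccc1)(c1ccccc1)c1ccccc1)C(=O)c1c(O[Si](C)(C)C(C)(C)C)c(C)cc2c(OC)c(Br)cc(OC)c12.[Br-] | intermediate (not isolated)
20 | 1-{6-bromo-2-[(tert-butyldimethylsilyl)oxy]-5,8-dimethoxy-3-methylnaphthalen-1-yl}-2-(triphenyl-λ5-phosphanylidene)propan-1-one | CC(=P(c1ccccc1)(c1ccccc1)c1ccccc1)C(=O)c1c(O[Si](C)(C)C(C)(C)C)c(C)cc2c(OC)c(Br)cc(OC)c12 | intermediate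
21 | (2R,3S,4R,5E)-7-{6-bromo-2-[(tert-butyldimethylsilyl)oxy]-5,8-dimethoxy-3-methylnaphthalen-1-yl}-3-[(tert-butyldimethylsilyl)oxy]-2,4,6-trimethyl-7-oxohept-5-enal | C/C(=C\[C@@H](C)[C@H](O[Si](C)(C)C(C)(C)C)[C@@H](C)C=O)C(=O)c1c(O[Si](C)(C)C(C)(C)C)c(C)cc2c(OC)c(Br)cc(OC)c12 | intermediate
22 | (2R,3S,4R,5E)-7-{6-bromo-2-[(tert-butyldimethylsilyl)oxy]-5,8-dimethoxy-3-methylnaphthalen-1-yl}-3-[(tert-butyldimethylsilyl)oxy]-2,4,6-trimethyl-7-oxohept-5-enoic acid | C/C(=C\[C@@H](C)[C@H](O[Si](C)(C)C(C)(C)C)[C@@H](C)C(=O)O)C(=O)c1c(O[Si](C)(C)C(C)(C)C)c(C)cc2c(OC)c(Br)cc(OC)c12 | intermediate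
23 | (2R,3S,4R,5E)-7-{6-bromo-2-[(tert-butyldimethylsilyl)oxy]-3-methyl-5,8-dioxo-5,8-dihydronaphthalen-1-yl}-3-[(tert-butyldimethylsilyl)oxy]-2,4,6-trimethyl-7-oxohept-5-enoic acid | C/C(=C\[C@@H](C)[C@H](O[Si](C)(C)C(C)(C)C)[C@@H](C)C(=O)O)C(=O)c1c(O[Si](C)(C)C(C)(C)C)c(C)cc2c1C(=O)C=C(Br)C2=O | intermediate
24 | (2R,3S,4R,5E)-7-(6-bromo-2-hydroxy-3-methyl-5,8-dioxo-5,8-dihydronaphthalen-1-yl)-3-hydroxy-2,4,6-trimethyl-7-oxohept-5-enoic acid | C/C(=C\[C@@H](C)[C@H](O)[C@@H](C)C(=O)O)C(=O)c1c(O)c(C)cc2c1C(=O)C=C(Br)C2=O | intermediate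
25 | (2R,3S,4R,5E)-7-(6-azido-2-hydroxy-3-methyl-5,8-dioxo-5,8-dihydronaphthalen-1-yl)-3-hydroxy-2,4,6-trimethyl-7-oxohept-5-enoic acid | C/C(=C\[C@@H](C)[C@H](O)[C@@H](C)C(=O)O)C(=O)c1c(O)c(C)cc2c1C(=O)C=C(N=[N+]=[N-])C2=O | intermediate (not isolated)
26 | (2R,3S,4R,5E)-7-(6-amino-2-hydroxy-3-methyl-5,8-dioxo-5,8-dihydronaphthalen-1-yl)-3-hydroxy-2,4,6-trimethyl-7-oxohept-5-enoic acid (CNP0236465.1) | C/C(=C\[C@@H](C)[C@H](O)[C@@H](C)C(=O)O)C(=O)c1c(O)c(C)cc2c1C(=O)C=C(N)C2=O | target

**Step count**

Total steps: 15. Longest linear sequence: 11 steps (steps 5–15, from 8); the C5 branch (steps 1–4) joins at step 11.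

**Three steps most likely to fail**

1. Step 11 (proposed new method). The thiourea may be tied up by the ylide oxygen or by Ph3PO, the rate gain over background may be too small, or the group selectivity may be only moderate. The fallback uses known chemistry; it sets out from dialdehyde 7 and ylide 20 and comes back to the route at acid 22. Dialdehyde 7 is oxidised (NaClO2, NaH2PO4, 2‑methylbut‑2‑ene) to the meso diacid F1, which Ac2O closes to the meso anhydride F2. Methanolysis of F2 under a cinchona‑alkaloid catalyst (a quinidine‑ or quinine‑derived bifunctional sulfonamide or the corresponding bis‑cinchona ether, whichever pseudo‑enantiomer gives the shown half‑ester) is an established organocatalytic anhydride desymmetrisation and gives the half‑ester F3. BH3·SMe2 reduces only the free acid to the hydroxy ester F4 (used at once to avoid lactonisation), and Dess–Martin oxidation gives the aldehyde ester F5. An ordinary uncatalysed Wittig reaction of F5 with 20 (toluene, 90 °C) gives the enone methyl ester F6, and Me3SnOH (1,2‑dichloroethane, 80 °C) cleaves the ester to 22.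

2. Step 6. The anaerobic one‑flask sequence may stall before aromatisation, or the aryl silyl ether may be partly lost and over‑methylated. The fallback sets out from 9 and 10 and comes back at 13. The cycloaddition is run as before, and 11 is then stirred with Et3N in CH2Cl2 open to air, so that HBr loss, enolisation and air oxidation give the isolable, stable naphthoquinone F7. After purification, F7 is reduced with aqueous Na2S2O4 to 12 and methylated (Me2SO4, K2CO3, acetone) to 13. This replaces redox‑neutral trapping by an oxidation/reduction pair through an isolated quinone.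

3. Step 9. Enol silylation of the twisted, hindered ketone may be incomplete, or NBS may brominate the arene. The fallback sets out from 16 and comes back at 18. Only the phenol is silylated (TBSOTf 1.1 equiv, 2,6‑lutidine, −78 °C) to give the mono‑silylated ketone F8, and the ketone is then brominated directly with phenyltrimethylammonium tribromide (THF, 0 °C; acid‑catalysed enol bromination) to give 18.

Further compounds

F1 | step 11 | meso-(2R,4S)-3-[(tert-butyldimethylsilyl)oxy]-2,4-dimethylpentanedioic acid | OC(=O)[C@@H](C)[C@H](O[Si](C)(C)C(C)(C)C)[C@@H](C)C(=O)O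
F2 | step 11 | meso-(3R,5S)-4-[(tert-butyldimethylsilyl)oxy]-3,5-dimethyloxane-2,6-dione (methyls cis, silyloxy trans to both) | O=C1[C@@H](C)[C@H](O[Si](C)(C)C(C)(C)C)[C@@H](C)C(=O)O1
F3 | step 11 | (2S,3S,4R)-3-[(tert-butyldimethylsilyl)oxy]-5-methoxy-2,4-dimethyl-5-oxopentanoic acid | OC(=O)[C@@H](C)[C@H](O[Si](C)(C)C(C)(C)C)[C@@H](C)C(=O)OC
F4 | step 11 | methyl (2R,3S,4R)-3-[(tert-butyldimethylsilyl)oxy]-5-hydroxy-2,4-dimethylpentanoate | OC[C@@H](C)[C@H](O[Si](C)(C)C(C)(C)C)[C@@H](C)C(=O)OC
F5 | step 11 | methyl (2R,3S,4S)-3-[(tert-butyldimethylsilyl)oxy]-2,4-dimethyl-5-oxopentanoate | O=C[C@@H](C)[C@H](O[Si](C)(C)C(C)(C)C)[C@@H](C)C(=O)OC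
F6 | step 11 | methyl (2R,3S,4R,5E)-7-{6-bromo-2-[(tert-butyldimethylsilyl)oxy]-5,8-dimethoxy-3-methylnaphthalen-1-yl}-3-[(tert-butyldimethylsilyl)oxy]-2,4,6-trimethyl-7-oxohept-5-enoate | C/C(=C\[C@@H](C)[C@H](O[Si](C)(C)C(C)(C)C)[C@@H](C)C(=O)OC)C(=O)c1c(O[Si](C)(C)C(C)(C)C)c(C)cc2c(OC)c(Br)cc(OC)c12
F7 | step 6 | 2-bromo-7-methyl-6-{[tri(propan-2-yl)silyl]oxy}naphthalene-1,4-dione | Cc1cc2C(=O)C(Br)=CC(=O)c2cc1O[Si](C(C)C)(C(C)C)C(C)C
F8 | step 9 | 1-{6-bromo-2-[(tert-butyldimethylsilyl)oxy]-5,8-dimethoxy-3-methylnaphthalen-1-yl}propan-1-one | CCC(=O)c1c(O[Si](C)(C)C(C)(C)C)c(C)cc2c(OC)c(Br)cc(OC)c12
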